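**Retrosynthetic overview**
1. Last bond: acetate on the primary glycerol hydroxyl; one acid step before it unmasks the methyl ketone and the glycerol diol.
2. Quaternary ring carbon (C10): 1,4-hydrosilylation of a 1-acylcyclohexene, then C-methylation of the exocyclic enolate anti to the neighbouring side chain.
3. Fragment union (C9–C10): proposed palladium/norbornene vicinal acylation with ipso-hydride termination of a cyclohexenyl triflate by a mixed carbonic anhydride of the side-chain acid.
4. Ring fragment: copper-catalysed asymmetric conjugate addition of a 3-oxobutyl equivalent to 4,4-dimethylcyclohex-2-enone (sets C5), enolate triflated in the same pot. Side chain: (R)-citronellic acid esterified with (S)-solketal, alkene cleaved to the acid (C13 and the glycerol centre come from the chiral pool).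
5. Ring order: the only carbocycle is bought in as the enone and is never formed or broken; the two dioxolane rings are protecting groups.

Assumption: the SMILES is taken literally, so the 3-oxobutyl chain and the acyl group on the ring are cis (ring methyl trans to the chain); ring centres (1R,2S), side-chain centre (3R), glycerol centre (2R).
Assumption: the copper/phosphoramidite addition to 4,4-dimethylcyclohex-2-enone follows the facial sense known for cyclohex-2-enone; if not, the antipodal ligand is used.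
Labels used below: C5 = ring CH carrying the oxobutyl chain; C10 = quaternary ring carbon; C9 = ketone carbon on C10; C13 = side-chain CH(CH3).

**Step 1**
Reactants: 1 (3R)-3,7-dimethyloct-6-enoic acid [(R)-citronellic acid]; 2 [(4S)-2,2-dimethyl-1,3-dioxolan-4-yl]methanol [(S)-solketal]
Product: 3 [(4R)-2,2-dimethyl-1,3-dioxolan-4-yl]methyl (3R)-3,7-dimethyloct-6-enoate
Conditions: DCC (1.1 equiv), 4-(dimethylamino)pyridine (0.1 equiv), CH2Cl2, 0 °C to rt
Reagents that add atoms: none
Why: Steglich esterification joins the primary alcohol of 2 to acid 1 without touching either chiral-pool stereocentre, which become C13 and the glycerol carbinol carbon of the target.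

**Step 2**
Reactants: 3 solketal ester of (R)-citronellic acid
Product: 5 (4R)-6-{[(4R)-2,2-dimethyl-1,3-dioxolan-4-yl]methoxy}-4-methyl-6-oxohexanoic acid, via aldehyde 4 (not isolated)
Conditions: RuCl3 hydrate (2 mol %), NaIO4 (4.1 equiv), MeCN/EtOAc/H2O, rt
Reagents that add atoms: sodium periodate [Na+].[O-]I(=O)(=O)=O; water O
Why: Sharpless RuO4 oxidative cleavage (RuCl3 reoxidised by NaIO4) cuts the trisubstituted alkene to acetone and an aldehyde that is oxidised on to the acid, while the ester, the acetonide and the methyl-bearing stereocentre are inert.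

**Step 3**
Reactants: 5 half-ester acid
Product: 6 (4R)-6-{[(4R)-2,2-dimethyl-1,3-dioxolan-4-yl]methoxy}-4-methyl-6-oxohexanoic isopropyl carbonic anhydride
Conditions: isopropyl chloroformate (1.05 equiv), N-methylmorpholine (1.05 equiv), THF, −15 °C, 30 min; filtered, concentrated, used at once
Reagents that add atoms: isopropyl chloroformate CC(C)OC(Cl)=O
Why: Acyl substitution at the chloroformate gives the mixed carbonic anhydride, an activated acyl donor that also carries the isopropoxy group used as hydride source in step 5.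

**Step 4**
Reactants: 7 2-(2-bromoethyl)-2-methyl-1,3-dioxolane; 8 4,4-dimethylcyclohex-2-en-1-one
Product: 12 (3R)-4,4-dimethyl-3-[2-(2-methyl-1,3-dioxolan-2-yl)ethyl]cyclohex-1-en-1-yl trifluoromethanesulfonate, via Grignard reagent 9 (not isolated), via diorganozinc 10 (not isolated), via zinc enolate 11 (not isolated)
Conditions: 7 (2.4 equiv), Mg, THF, 25 °C; Zn(OMe)2 (1.2 equiv), Et2O, rt, solids spun off, solvent changed to toluene; Cu(OTf)2 (2 mol %), (S,R,R)-O,O'-(1,1'-binaphthalene-2,2'-diyl) N,N-bis(1-phenylethyl)phosphoramidite (4 mol %), 8 (1 equiv), toluene, −30 °C, 16 h; then Tf2O (1.5 equiv), −30 to 0 °C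
Reagents that add atoms: trifluoromethanesulfonic anhydride O=S(=O)(OS(=O)(=O)C(F)(F)F)C(F)(F)F
Why: Copper-catalysed asymmetric conjugate addition of a diorganozinc with a binaphthol phosphoramidite ligand (Feringa type) sets C5 by ligand control of the enone face, and O-triflation of the regiodefined zinc enolate fixes the double bond toward C10.

**Step 5**
Reactants: 12 cyclohexenyl triflate; 6 mixed carbonic anhydride
Product: 13 [(4R)-2,2-dimethyl-1,3-dioxolan-4-yl]methyl (3R)-6-{(6S)-5,5-dimethyl-6-[2-(2-methyl-1,3-dioxolan-2-yl)ethyl]cyclohex-1-en-1-yl}-3-methyl-6-oxohexanoate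
Conditions: Pd(OAc)2 (10 mol %), tri(2-furyl)phosphine (25 mol %), N-methylbicyclo[2.2.1]hept-2-ene-2-carboxamide (50 mol %), Cs2CO3 (2.5 equiv), 6 (2 equiv), toluene/1,4-dioxane, 90 °C
Reagents that add atoms: none
Why: Proposed new method: a palladium/norbornene (Catellani-type) vicinal C–H acylation with ipso-hydride termination on a cyclohexenyl triflate with an aliphatic acyl donor, in which oxidative addition of the C–OTf bond to zerovalent palladium, norbornene insertion and palladation of the neighbouring vinyl C–H give a five-membered divalent palladium palladacycle that anhydride 6 acylates at that carbon through a tetravalent palladium acyl, after which norbornene is extruded and the isopropoxide freed by decarboxylation transfers hydride by β-hydride elimination so that reductive elimination leaves C–H where the triflate stood; the closest known reaction types are the ortho-acylation/ipso-hydrogenation of aryl iodides with isopropyl carbonic anhydrides and the alkenyl Catellani alkylation/arylation of cyclic enol triflates, and the step makes the C9–C10 bond that unites the two fragments while shifting the functionalised carbon one position along the ring, with C5 untouched.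

**Step 6**
Reactants: 13 enone
Product: 14 [(4R)-2,2-dimethyl-1,3-dioxolan-4-yl]methyl (3R)-6-{(2S)-3,3-dimethyl-2-[2-(2-methyl-1,3-dioxolan-2-yl)ethyl]cyclohexylidene}-3-methyl-6-[(triethylsilyl)oxy]hexanoate (E/Z mixture)
Conditions: Et3SiH (1.5 equiv), RhCl(PPh3)3 (2 mol %), toluene, 60 °C
Reagents that add atoms: triethylsilane CC[SiH](CC)CC
Why: Rhodium-catalysed 1,4-hydrosilylation of the enone with a monohydrosilane delivers hydride to the unsubstituted β-carbon and gives the tetrasubstituted silyl enol ether regiospecifically, leaving esters and acetals alone.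

**Step 7**
Reactants: 14 triethylsilyl enol ether
Product: 16 [(4R)-2,2-dimethyl-1,3-dioxolan-4-yl]methyl (3R)-3-methyl-6-oxo-6-{(1R,2S)-1,3,3-trimethyl-2-[2-(2-methyl-1,3-dioxolan-2-yl)ethyl]cyclohexyl}hexanoate, via ammonium enolate 15 (not isolated)
Conditions: anhydrous benzyltrimethylammonium fluoride (1.2 equiv), MeI (5 equiv), 4 Å molecular sieves, THF, −78 to 0 °C
Reagents that add atoms: iodomethane CI
Why: Fluoride-induced regiospecific enolate generation and C-alkylation (Kuwajima–Nakamura type) makes the quaternary C10 centre, with methyl iodide attacking the exocyclic enolate on the face opposite the vicinal C5 side chain (the geminal methyls shield both faces alike), so methyl ends up trans and the acyl group cis to that chain.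

**Step 8**
Reactants: 16 doubly protected keto ester
Product: 17 (2R)-2,3-dihydroxypropyl (3R)-3-methyl-6-oxo-6-[(1R,2S)-1,3,3-trimethyl-2-(3-oxobutyl)cyclohexyl]hexanoate
Conditions: 1 M HCl/THF (1:4), 25 °C, 3 h; NaHCO3 quench at 0 °C
Reagents that add atoms: water O
Why: Acid-catalysed acetal hydrolysis removes the dioxolane and the acetonide together, and at room temperature the esters and all four stereocentres are unaffected.

**Step 9**
Reactants: 17 monoacylglycerol diol
Product: 18 (2R)-3-acetoxy-2-hydroxypropyl (3R)-3-methyl-6-oxo-6-[(1R,2S)-1,3,3-trimethyl-2-(3-oxobutyl)cyclohexyl]hexanoate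
Conditions: AcCl (1.05 equiv), 2,4,6-collidine (2 equiv), CH2Cl2, −78 °C
Reagents that add atoms: acetyl chloride CC(Cl)=O
Why: Kinetically controlled acylation at low temperature with acetyl chloride and the hindered base 2,4,6-collidine selects the primary over the secondary hydroxyl, completing the 1,3-diacylglycerol without acyl migration.

**Compound list**
1 | (3R)-3,7-dimethyloct-6-enoic acid, (R)-citronellic acid | CC(C)=CCC[C@@H](C)CC(=O)O | starting material
2 | [(4S)-2,2-dimethyl-1,3-dioxolan-4-yl]methanol, (S)-solketal | OC[C@H]1COC(C)(C)O1 | starting material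
3 | [(4R)-2,2-dimethyl-1,3-dioxolan-4-yl]methyl (3R)-3,7-dimethyloct-6-enoate | CC(C)=CCC[C@@H](C)CC(=O)OC[C@H]1COC(C)(C)O1 | intermediate
4 | [(4R)-2,2-dimethyl-1,3-dioxolan-4-yl]methyl (3R)-3-methyl-6-oxohexanoate | O=CCC[C@@H](C)CC(=O)OC[C@H]1COC(C)(C)O1 | intermediate
5 | (4R)-6-{[(4R)-2,2-dimethyl-1,3-dioxolan-4-yl]methoxy}-4-methyl-6-oxohexanoic acid | OC(=O)CC[C@@H](C)CC(=O)OC[C@H]1COC(C)(C)O1 | intermediate
6 | (4R)-6-{[(4R)-2,2-dimethyl-1,3-dioxolan-4-yl]methoxy}-4-methyl-6-oxohexanoic isopropyl carbonic anhydride | CC(C)OC(=O)OC(=O)CC[C@@H](C)CC(=O)OC[C@H]1COC(C)(C)O1 | intermediate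
7 | 2-(2-bromoethyl)-2-methyl-1,3-dioxolane | CC1(CCBr)OCCO1 | starting material
8 | 4,4-dimethylcyclohex-2-en-1-one | CC1(C)CCC(=O)C=C1 | starting material
9 | [2-(2-methyl-1,3-dioxolan-2-yl)ethyl]magnesium bromide | CC1(CC[Mg]Br)OCCO1 | intermediate
10 | bis[2-(2-methyl-1,3-dioxolan-2-yl)ethyl]zinc | CC1(CC[Zn]CCC2(C)OCCO2)OCCO1 | intermediate
11 | [2-(2-methyl-1,3-dioxolan-2-yl)ethyl]zinc (3R)-4,4-dimethyl-3-[2-(2-methyl-1,3-dioxolan-2-yl)ethyl]cyclohex-1-en-1-olate | CC1(OCCO1)CC[C@H]1C(C)(C)CCC(O[Zn]CCC2(C)OCCO2)=C1 | intermediate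
12 | (3R)-4,4-dimethyl-3-[2-(2-methyl-1,3-dioxolan-2-yl)ethyl]cyclohex-1-en-1-yl trifluoromethanesulfonate | CC1(OCCO1)CC[C@H]1C(C)(C)CCC(OS(=O)(=O)C(F)(F)F)=C1 | intermediate
13 | [(4R)-2,2-dimethyl-1,3-dioxolan-4-yl]methyl (3R)-6-{(6S)-5,5-dimethyl-6-[2-(2-methyl-1,3-dioxolan-2-yl)ethyl]cyclohex-1-en-1-yl}-3-methyl-6-oxohexanoate | CC1(OCCO1)CC[C@H]1C(C)(C)CCC=C1C(=O)CC[C@@H](C)CC(=O)OC[C@H]1COC(C)(C)O1 | intermediate
14 | [(4R)-2,2-dimethyl-1,3-dioxolan-4-yl]methyl (3R)-6-{(2S)-3,3-dimethyl-2-[2-(2-methyl-1,3-dioxolan-2-yl)ethyl]cyclohexylidene}-3-methyl-6-[(triethylsilyl)oxy]hexanoate, E/Z mixture | CC1(OCCO1)CC[C@H]1C(C)(C)CCCC1=C(O[Si](CC)(CC)CC)CC[C@@H](C)CC(=O)OC[C@H]1COC(C)(C)O1 | intermediate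
15 | benzyltrimethylammonium enolate of the ring ketone (oxygen anion in place of the silyloxy group of 14) | CC1(OCCO1)CC[C@H]1C(C)(C)CCCC1=C([O-])CC[C@@H](C)CC(=O)OC[C@H]1COC(C)(C)O1.C[N+](C)(C)Cc1ccccc1 | intermediate
16 | [(4R)-2,2-dimethyl-1,3-dioxolan-4-yl]methyl (3R)-3-methyl-6-oxo-6-{(1R,2S)-1,3,3-trimethyl-2-[2-(2-methyl-1,3-dioxolan-2-yl)ethyl]cyclohexyl}hexanoate | CC1(OCCO1)CC[C@H]1C(C)(C)CCC[C@@]1(C)C(=O)CC[C@@H](C)CC(=O)OC[C@H]1COC(C)(C)O1 | intermediate
17 | (2R)-2,3-dihydroxypropyl (3R)-3-methyl-6-oxo-6-[(1R,2S)-1,3,3-trimethyl-2-(3-oxobutyl)cyclohexyl]hexanoate | CC(=O)CC[C@H]1C(C)(C)CCC[C@@]1(C)C(=O)CC[C@@H](C)CC(=O)OC[C@H](O)CO | intermediate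
18 | (2R)-3-acetoxy-2-hydroxypropyl (3R)-3-methyl-6-oxo-6-[(1R,2S)-1,3,3-trimethyl-2-(3-oxobutyl)cyclohexyl]hexanoate | CC(=O)CC[C@H]1C(C)(C)CCC[C@@]1(C)C(=O)CC[C@@H](C)CC(=O)OC[C@H](O)COC(C)=O | target

**Totals**
Total step count: 9.
Longest linear sequence: 8 (steps 1, 2, 3, 5, 6, 7, 8, 9; step 4 is the convergent branch).

**Three steps most likely to fail**

Step 5, the proposed new acylation. The risks are cyclopropanation of the alkenyl–norbornyl palladium species, simple reduction of the triflate, decarbonylation of the aliphatic acyl group, and crowding next to C5. The fallback uses known chemistry only; it sets out from ester 3 and from zinc enolate 11 (step 4 stopped before the triflation) and comes back at enone 13. Ozonolysis of 3 (O3, CH2Cl2, −78 °C, then PPh3) gives aldehyde 4 as an isolated compound. Enolate 11 is trapped with 4 instead of Tf2O (tandem conjugate addition–aldol) to give the β-hydroxy ketone F1 as a mixture at the two new centres. Mesylation (MsCl, Et3N, 0 °C) gives the mesylate F2, which DBU eliminates to the exocyclic alkylidene ketone F3. Nucleophilic epoxidation (t-BuOOH, DBU, CH2Cl2) gives the spiro-epoxy ketone F4. Wharton transposition (N2H4 hydrate, AcOH, MeOH, 0 °C to rt) runs through the epoxy hydrazone F5 to the allylic alcohol F6, which Dess–Martin periodinane oxidises to 13.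

Step 4, conjugate addition and triflation. The risks are salt or THF carried over with the functionalised zinc reagent (lower ee), the neopentyl β-carbon, and attack of Tf2O on the dioxolane. The fallback sets out from bromide 7 (as Grignard reagent 9) and comes back at triflate 12. Commercial 4,4-dimethylcyclohexane-1,3-dione with EtOH and p-toluenesulfonic acid (benzene, water removal) gives 3-ethoxy-6,6-dimethylcyclohex-2-en-1-one F7. Addition of 9 (CeCl3, THF, −78 °C) gives the tertiary carbinol F8, which on dilute oxalic acid work-up collapses to 4,4-dimethyl-3-[2-(2-methyl-1,3-dioxolan-2-yl)ethyl]cyclohex-2-en-1-one F9 (Stork–Danheiser transposition). Copper hydride asymmetric conjugate reduction (CuCl, NaOt-Bu, one enantiomer of 2,2'-bis(di-p-tolylphosphino)-1,1'-binaphthyl chosen for the required face, Ph2SiH2, toluene, 0 °C) sets C5 by hydride delivery and gives the diphenylsilyl enol ether F10. MeLi (THF, 0 °C) converts F10 into the lithium enolate F11, and PhNTf2 gives 12.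

Step 7, quaternary methylation. The risks are incomplete facial selectivity, O-methylation, and proton transfer to the less substituted enolate. The fallback sets out from silyl enol ether 14 and comes back at diol 17. Furukawa cyclopropanation (Et2Zn, CH2I2, CH2Cl2, 0 °C) on the face opposite the C5 chain gives the siloxycyclopropane F12. Aqueous HCl in THF (25 to 45 °C) removes the silyl group and both acetals to give the cyclopropanol F13, which ring-opens under the same acid at the bond between the carbinol carbon and the CH2 group (Conia-type α-methylation), giving 17 directly.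

**Further compounds**
F1 | step 5 | [(4R)-2,2-dimethyl-1,3-dioxolan-4-yl]methyl (3R)-6-{(2R)-3,3-dimethyl-2-[2-(2-methyl-1,3-dioxolan-2-yl)ethyl]-6-oxocyclohexyl}-6-hydroxy-3-methylhexanoate, mixture at ring C1 and the carbinol carbon | CC1(OCCO1)CC[C@H]1C(C)(C)CCC(=O)C1C(O)CC[C@@H](C)CC(=O)OC[C@H]1COC(C)(C)O1
F2 | step 5 | methanesulfonate ester of F1 at the carbinol oxygen | CC1(OCCO1)CC[C@H]1C(C)(C)CCC(=O)C1C(OS(C)(=O)=O)CC[C@@H](C)CC(=O)OC[C@H]1COC(C)(C)O1
F3 | step 5 | [(4R)-2,2-dimethyl-1,3-dioxolan-4-yl]methyl (3R)-6-{(2S)-3,3-dimethyl-2-[2-(2-methyl-1,3-dioxolan-2-yl)ethyl]-6-oxocyclohexylidene}-3-methylhexanoate | CC1(OCCO1)CC[C@H]1C(C)(C)CCC(=O)C1=CCC[C@@H](C)CC(=O)OC[C@H]1COC(C)(C)O1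
F4 | step 5 | spiro-epoxy ketone from F3 (oxirane across the exocyclic alkene, epoxide diastereomers) | CC1(OCCO1)CC[C@H]2C(C)(C)CCC(=O)C23OC3CC[C@@H](C)CC(=O)OC[C@H]1COC(C)(C)O1
F5 | step 5 | hydrazone of epoxy ketone F4 | CC1(OCCO1)CC[C@H]2C(C)(C)CCC(=NN)C23OC3CC[C@@H](C)CC(=O)OC[C@H]1COC(C)(C)O1
F6 | step 5 | [(4R)-2,2-dimethyl-1,3-dioxolan-4-yl]methyl (3R)-6-{(6S)-5,5-dimethyl-6-[2-(2-methyl-1,3-dioxolan-2-yl)ethyl]cyclohex-1-en-1-yl}-6-hydroxy-3-methylhexanoate, carbinol epimers | CC1(OCCO1)CC[C@H]1C(C)(C)CCC=C1C(O)CC[C@@H](C)CC(=O)OC[C@H]1COC(C)(C)O1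
F7 | step 4 | 3-ethoxy-6,6-dimethylcyclohex-2-en-1-one | CCOC1=CC(=O)C(C)(C)CC1
F8 | step 4 | 3-ethoxy-6,6-dimethyl-1-[2-(2-methyl-1,3-dioxolan-2-yl)ethyl]cyclohex-2-en-1-ol | CCOC1=CC(O)(CCC2(C)OCCO2)C(C)(C)CC1
F9 | step 4 | 4,4-dimethyl-3-[2-(2-methyl-1,3-dioxolan-2-yl)ethyl]cyclohex-2-en-1-one | CC1(OCCO1)CCC1=CC(=O)CCC1(C)C
F10 | step 4 | {[(3R)-4,4-dimethyl-3-[2-(2-methyl-1,3-dioxolan-2-yl)ethyl]cyclohex-1-en-1-yl]oxy}diphenylsilane | CC1(OCCO1)CC[C@H]1C(C)(C)CCC(O[SiH](c2ccccc2)c2ccccc2)=C1
F11 | step 4 | lithium (3R)-4,4-dimethyl-3-[2-(2-methyl-1,3-dioxolan-2-yl)ethyl]cyclohex-1-en-1-olate | CC1(OCCO1)CC[C@H]1C(C)(C)CCC(O[Li])=C1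
F12 | step 7 | spiro siloxycyclopropane from 14 (CH2 added across the enol ether double bond, anti to the C5 chain; triethylsilyloxy on the cyclopropane carbon that carries the hexanoate chain) | CC1(OCCO1)CC[C@H]2C(C)(C)CCC[C@]23CC3(O[Si](CC)(CC)CC)CC[C@@H](C)CC(=O)OC[C@H]1COC(C)(C)O1
F13 | step 7 | cyclopropanol from F12 with silyl group, dioxolane and acetonide removed | CC(=O)CC[C@H]2C(C)(C)CCC[C@]23CC3(O)CC[C@@H](C)CC(=O)OC[C@H](O)CO
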